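**Retrosynthetic overview**
- The C3 formyl group comes from a silyl-protected CH2OH (desilylation, Dess–Martin oxidation); the catechol is released last by hydrogenolysis of two benzyl ethers.
- The C4 acetate arm comes from SN2′ attack (Michael addition–elimination) of an allyl hydroxytyrosyl malonate on the 6-methoxy C4=C5 enoate acetal. That acetal is made from the C4 ketone by Luche reduction and acid-catalysed allylic transposition. A Lewis-acid substitution of a C4 leaving group is not used, because the O1-stabilised allyl cation is expected to take carbon nucleophiles at C6.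
- The plan rests on the single ring, the dihydropyran O1–C2(Me)–C3–C4–C5(CO2Me)=C6. O1–C2 with its methyl is acetaldehyde, and C3–C4–C5(CO2Me)=C6 is a 1-methoxy-3-silyloxy diene from a 2-(methoxymethylene)-3-oxo ester. One catalytic asymmetric hetero-Diels–Alder reaction forms C2–C3 and O1–C6, closes this ring and sets C2 and C3.
- The diene comes from methyl acetoacetate dianion, (triisopropylsiloxy)methyl chloride, trimethyl orthoformate and TBSOTf. The malonate comes from hydroxytyrosol, benzyl bromide, Meldrum's acid and allyl bromide.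

Key step: step 4

Remark on the chemistry: the complex CrCl(L1) built from (1R,2S)-1-aminoindan-2-ol is assumed to expose the Re face of acetaldehyde (giving 2S); if the sense is the reverse, the mirror-image complex from (1S,2R)-1-aminoindan-2-ol is used.

Step 1
Reactants: 1 methyl acetoacetate; 2 (triisopropylsiloxy)methyl chloride
Product: 3 methyl 3-oxo-5-(triisopropylsilyloxy)pentanoate
Conditions: NaH, THF, 0 °C; n-BuLi, 0 °C; then 2, −78 → 0 °C
Reagents that add atoms: none
Why: Huckin–Weiler γ-alkylation, in which the dianion of 1 reacts at its terminal carbon with the α-chloro ether 2 as it does with benzyl chloromethyl ether, so that the future C3 hydroxymethyl arm arrives already silylated.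

Step 2
Reactants: 3 methyl 3-oxo-5-(triisopropylsilyloxy)pentanoate; 4 trimethyl orthoformate
Product: 5 methyl 2-(methoxymethylene)-3-oxo-5-(triisopropylsilyloxy)pentanoate (E/Z mixture)
Conditions: Ac2O, 110 °C, volatiles distilled off
Reagents that add atoms: none
Why: Alkoxymethylenation (Claisen-type condensation of the doubly activated methylene with the orthoformate, driven by acetylation of the methanol released) touches only C2, and the E/Z mixture is of no consequence later.

Step 3
Reactants: 5 methyl 2-(methoxymethylene)-3-oxo-5-(triisopropylsilyloxy)pentanoate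
Product: 6 methyl (2Z,3Z)-3-(tert-butyldimethylsilyloxy)-2-(methoxymethylene)-5-(triisopropylsilyloxy)pent-3-enoate
Conditions: TBSOTf, Et3N, Et2O, 0 °C
Reagents that add atoms: tert-butyldimethylsilyl trifluoromethanesulfonate, CC(C)(C)[Si](C)(C)OS(=O)(=O)C(F)(F)F
Why: Soft enolisation and O-silylation of the only enolisable position gives the 1-methoxy-3-silyloxy diene, the (Z)-enol ether being the expected thermodynamic isomer, which places the CH2OTIPS group outside the s-cis diene.

Step 4
Reactants: 6 methyl (2Z,3Z)-3-(tert-butyldimethylsilyloxy)-2-(methoxymethylene)-5-(triisopropylsilyloxy)pent-3-enoate; 7 acetaldehyde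
Product: 9 methyl (2S,3R)-2-methyl-4-oxo-3-[(triisopropylsilyloxy)methyl]-3,4-dihydro-2H-pyran-5-carboxylate (2,3-cis), via silyl enol ether cycloadduct 8 (not isolated)
Conditions: CrCl(L1) (5 mol %; trivalent chromium, L1 = dianionic tridentate Schiff base of (1R,2S)-1-aminoindan-2-ol and 3-(1-adamantyl)-2-hydroxy-5-methylbenzaldehyde), 4 Å MS, 7 (excess), t-BuOMe, 0 °C → rt, sealed; then CF3CO2H (cat.), CH2Cl2, 0 °C
Reagents that add atoms: none
Why: Acetaldehyde bound to the chiral Lewis acid is attacked at carbon by the silyl enol ether terminus C3 while its oxygen bonds to the methoxy-bearing C6, either in a concerted asynchronous endo [4+2] transition state or by Mukaiyama aldol addition followed by 6-endo oxa-Michael closure; CF3CO2H then expels methanol and the enol silyl group from cycloadduct 8. The closest known reaction is the chromium- or titanium-catalysed hetero-Diels–Alder reaction of 1-methoxy-3-silyloxy (Danishefsky-type) dienes with unactivated aliphatic aldehydes. The one ring (O1–C2–C3–C4–C5–C6) closes by this [4+2] cycloaddition, which forms C2–C3 and O1–C6. C2 is set by the ligand, which leaves the Re face of the aldehyde open; C3 is set relative to C2 by the (Z) enol ether geometry together with the endo placement of the aldehyde methyl group away from the bulky catalyst, which should give the 2,3-cis product. The step needs regioselectivity, secured by the diene polarity (nucleophilic C3, acetal-type C6), which the C5 ester on the central diene carbon does not reverse although it lowers the rate; the methoxymethylene geometry is immaterial because methanol is lost.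

Step 5
Reactants: 9 methyl (2S,3R)-2-methyl-4-oxo-3-[(triisopropylsilyloxy)methyl]-3,4-dihydro-2H-pyran-5-carboxylate
Product: 10 methyl (2S,3S)-4-hydroxy-2-methyl-3-[(triisopropylsilyloxy)methyl]-3,4-dihydro-2H-pyran-5-carboxylate (2,3-cis; C4 carbinol configuration open)
Conditions: NaBH4, CeCl3·7H2O, MeOH, −78 °C
Reagents that add atoms: none
Why: Luche reduction, in which the cerium-activated ketone is reduced 1,2 by the hard methoxyborohydride in preference to conjugate addition at C6; the new C4 carbinol centre is erased in step 6.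

Step 6
Reactants: 10 methyl (2S,3S)-4-hydroxy-2-methyl-3-[(triisopropylsilyloxy)methyl]-3,4-dihydro-2H-pyran-5-carboxylate
Product: 11 methyl (2S,3R)-6-methoxy-2-methyl-3-[(triisopropylsilyloxy)methyl]-3,6-dihydro-2H-pyran-5-carboxylate (both C6 anomers)
Conditions: CSA (cat.), MeOH–CH2Cl2, 0 °C → rt; Et3N quench
Reagents that add atoms: methanol, CO
Why: Ferrier-type allylic transposition, in which ionisation at C4 gives the O1-stabilised allyl cation that methanol captures at the oxocarbenium carbon C6, the acetal–enoate isomer also being the expected thermodynamic sink; C2 and C3 are not involved.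

Step 7
Reactants: 12 hydroxytyrosol
Product: 13 2-[3,4-bis(benzyloxy)phenyl]ethanol
Conditions: BnBr (2.1 equiv), K2CO3, acetone, reflux, N2
Reagents that add atoms: benzyl bromide, BrCc1ccccc1
Why: Williamson etherification, carbonate deprotonating only the phenols so that the aliphatic hydroxyl stays free.

Step 8
Reactants: 13 2-[3,4-bis(benzyloxy)phenyl]ethanol; 14 Meldrum's acid
Product: 15 3-{2-[3,4-bis(benzyloxy)phenyl]ethoxy}-3-oxopropanoic acid
Conditions: toluene, 100 °C
Reagents that add atoms: none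
Why: Thermal alcoholysis of Meldrum's acid (ring opening with loss of acetone) gives the malonic half ester of the primary alcohol directly.

Step 9
Reactants: 15 3-{2-[3,4-bis(benzyloxy)phenyl]ethoxy}-3-oxopropanoic acid
Product: 16 allyl 2-[3,4-bis(benzyloxy)phenyl]ethyl malonate
Conditions: allyl bromide, KHCO3, DMF, rt
Reagents that add atoms: allyl bromide, C=CCBr
Why: Carboxylate O-alkylation (SN2), hydrogencarbonate being too weak a base to deprotonate and C-allylate the malonate methylene.

Step 10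
Reactants: 11 methyl (2S,3R)-6-methoxy-2-methyl-3-[(triisopropylsilyloxy)methyl]-3,6-dihydro-2H-pyran-5-carboxylate; 16 allyl 2-[3,4-bis(benzyloxy)phenyl]ethyl malonate
Product: 17 1-allyl 3-{2-[3,4-bis(benzyloxy)phenyl]ethyl} 2-{(2S,3R,4R)-5-(methoxycarbonyl)-2-methyl-3-[(triisopropylsilyloxy)methyl]-3,4-dihydro-2H-pyran-4-yl}malonate (epimers at the malonate carbon)
Conditions: 16 (1.5 equiv), NaH (1.4 equiv), THF–DMF, 0 °C; then 11, rt → 50 °C
Reagents that add atoms: none
Why: Michael addition of the sodium malonate to C4 of the enoate followed by E1cB loss of the C6 methoxide from the ester enolate (overall SN2′ conjugate addition–elimination, as with Morita–Baylis–Hillman acetates) restores the C5=C6 enol ether, and the nucleophile should enter C4 anti to the neighbouring C3 silyloxymethyl group, setting the 3,4-trans relation.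

Step 11
Reactants: 17 1-allyl 3-{2-[3,4-bis(benzyloxy)phenyl]ethyl} 2-{(2S,3R,4R)-5-(methoxycarbonyl)-2-methyl-3-[(triisopropylsilyloxy)methyl]-3,4-dihydro-2H-pyran-4-yl}malonate
Product: 19 methyl (2S,3R,4S)-4-{2-[2-(3,4-bis(benzyloxy)phenyl)ethoxy]-2-oxoethyl}-2-methyl-3-[(triisopropylsilyloxy)methyl]-3,4-dihydro-2H-pyran-5-carboxylate, via malonic half acid 18 (not isolated)
Conditions: Pd(OAc)2 (cat.), PPh3, HCO2H, Et3N, 1,4-dioxane, rt → 95 °C
Reagents that add atoms: none
Why: Tsuji deallylation, in which zerovalent palladium formed in the flask ionises the allyl ester and formate reduces the allyl fragment to propene, after which the malonic half acid decarboxylates on heating; benzyl ethers, the silyl ether and the enol ether ester are inert and no ring stereocentre is touched.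

Step 12
Reactants: 19 methyl (2S,3R,4S)-4-{2-[2-(3,4-bis(benzyloxy)phenyl)ethoxy]-2-oxoethyl}-2-methyl-3-[(triisopropylsilyloxy)methyl]-3,4-dihydro-2H-pyran-5-carboxylate
Product: 20 methyl (2S,3R,4S)-4-{2-[2-(3,4-bis(benzyloxy)phenyl)ethoxy]-2-oxoethyl}-3-(hydroxymethyl)-2-methyl-3,4-dihydro-2H-pyran-5-carboxylate
Conditions: HF·pyridine, pyridine, THF, 0 °C → rt
Reagents that add atoms: none
Why: Fluoride desilylation under buffered, weakly acidic conditions frees the primary alcohol without base, so that lactonisation onto the C4 arm ester is held back; the alcohol is used at once.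

Step 13
Reactants: 20 methyl (2S,3R,4S)-4-{2-[2-(3,4-bis(benzyloxy)phenyl)ethoxy]-2-oxoethyl}-3-(hydroxymethyl)-2-methyl-3,4-dihydro-2H-pyran-5-carboxylate
Product: 21 methyl (2S,3S,4S)-4-{2-[2-(3,4-bis(benzyloxy)phenyl)ethoxy]-2-oxoethyl}-3-formyl-2-methyl-3,4-dihydro-2H-pyran-5-carboxylate
Conditions: Dess–Martin periodinane, pyridine, CH2Cl2, 0 °C
Reagents that add atoms: none
Why: Dess–Martin oxidation under pyridine buffering is mild enough to leave the epimerisable C3 centre and the β-alkoxy aldehyde (prone to retro-oxa-Michael ring opening under base) intact, and the catechol is still masked.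

Step 14
Reactants: 21 methyl (2S,3S,4S)-4-{2-[2-(3,4-bis(benzyloxy)phenyl)ethoxy]-2-oxoethyl}-3-formyl-2-methyl-3,4-dihydro-2H-pyran-5-carboxylate
Product: 22 methyl (2S,3S,4S)-4-{2-[2-(3,4-dihydroxyphenyl)ethoxy]-2-oxoethyl}-3-formyl-2-methyl-3,4-dihydro-2H-pyran-5-carboxylate (CNP0172886.2)
Conditions: H2 (1 atm), Pd/C (palladium on carbon), EtOAc, rt
Reagents that add atoms: none
Why: Hydrogenolysis of the two aryl benzyl ethers is fast and neutral, so the aliphatic aldehyde, the push–pull C5=C6 bond and the C3 centre should survive a short exposure.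

**Compound list**
1 | methyl acetoacetate | COC(=O)CC(C)=O | starting material
2 | (triisopropylsiloxy)methyl chloride | ClCO[Si](C(C)C)(C(C)C)C(C)C | starting material
3 | methyl 3-oxo-5-(triisopropylsilyloxy)pentanoate | COC(=O)CC(=O)CCO[Si](C(C)C)(C(C)C)C(C)C | intermediate
4 | trimethyl orthoformate | COC(OC)OC | starting material
5 | methyl 2-(methoxymethylene)-3-oxo-5-(triisopropylsilyloxy)pentanoate (E/Z mixture, geometry left open) | COC=C(C(=O)OC)C(=O)CCO[Si](C(C)C)(C(C)C)C(C)C | intermediate
6 | methyl (2Z,3Z)-3-(tert-butyldimethylsilyloxy)-2-(methoxymethylene)-5-(triisopropylsilyloxy)pent-3-enoate | CO/C=C(\C(=O)OC)/C(O[Si](C)(C)C(C)(C)C)=C/CO[Si](C(C)C)(C(C)C)C(C)C | intermediate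
7 | acetaldehyde | CC=O | starting material
8 | methyl (2S,3R)-4-(tert-butyldimethylsilyloxy)-6-methoxy-2-methyl-3-[(triisopropylsilyloxy)methyl]-3,6-dihydro-2H-pyran-5-carboxylate (C6 as formed) | COC(=O)C1=C(O[Si](C)(C)C(C)(C)C)[C@H](CO[Si](C(C)C)(C(C)C)C(C)C)[C@H](C)OC1OC | intermediate
9 | methyl (2S,3R)-2-methyl-4-oxo-3-[(triisopropylsilyloxy)methyl]-3,4-dihydro-2H-pyran-5-carboxylate | COC(=O)C1=CO[C@@H](C)[C@@H](CO[Si](C(C)C)(C(C)C)C(C)C)C1=O | intermediate
10 | methyl (2S,3S)-4-hydroxy-2-methyl-3-[(triisopropylsilyloxy)methyl]-3,4-dihydro-2H-pyran-5-carboxylate (C4 open) | COC(=O)C1=CO[C@@H](C)[C@@H](CO[Si](C(C)C)(C(C)C)C(C)C)C1O | intermediate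
11 | methyl (2S,3R)-6-methoxy-2-methyl-3-[(triisopropylsilyloxy)methyl]-3,6-dihydro-2H-pyran-5-carboxylate (C6 anomers) | COC(=O)C1=C[C@H](CO[Si](C(C)C)(C(C)C)C(C)C)[C@H](C)OC1OC | intermediate
12 | hydroxytyrosol | OCCc1ccc(O)c(O)c1 | starting material
13 | 2-[3,4-bis(benzyloxy)phenyl]ethanol | OCCc1ccc(OCc2ccccc2)c(OCc2ccccc2)c1 | intermediate
14 | Meldrum's acid (2,2-dimethyl-1,3-dioxane-4,6-dione) | CC1(C)OC(=O)CC(=O)O1 | starting material
15 | 3-{2-[3,4-bis(benzyloxy)phenyl]ethoxy}-3-oxopropanoic acid | OC(=O)CC(=O)OCCc1ccc(OCc2ccccc2)c(OCc2ccccc2)c1 | intermediate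
16 | allyl 2-[3,4-bis(benzyloxy)phenyl]ethyl malonate | C=CCOC(=O)CC(=O)OCCc1ccc(OCc2ccccc2)c(OCc2ccccc2)c1 | intermediate
17 | 1-allyl 3-{2-[3,4-bis(benzyloxy)phenyl]ethyl} 2-{(2S,3R,4R)-5-(methoxycarbonyl)-2-methyl-3-[(triisopropylsilyloxy)methyl]-3,4-dihydro-2H-pyran-4-yl}malonate (malonate carbon open) | COC(=O)C1=CO[C@@H](C)[C@@H](CO[Si](C(C)C)(C(C)C)C(C)C)[C@@H]1C(C(=O)OCC=C)C(=O)OCCc1ccc(OCc2ccccc2)c(OCc2ccccc2)c1 | intermediate
18 | 3-{2-[3,4-bis(benzyloxy)phenyl]ethoxy}-2-{(2S,3R,4R)-5-(methoxycarbonyl)-2-methyl-3-[(triisopropylsilyloxy)methyl]-3,4-dihydro-2H-pyran-4-yl}-3-oxopropanoic acid (malonate carbon open) | COC(=O)C1=CO[C@@H](C)[C@@H](CO[Si](C(C)C)(C(C)C)C(C)C)[C@@H]1C(C(=O)O)C(=O)OCCc1ccc(OCc2ccccc2)c(OCc2ccccc2)c1 | intermediate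
19 | methyl (2S,3R,4S)-4-{2-[2-(3,4-bis(benzyloxy)phenyl)ethoxy]-2-oxoethyl}-2-methyl-3-[(triisopropylsilyloxy)methyl]-3,4-dihydro-2H-pyran-5-carboxylate | COC(=O)C1=CO[C@@H](C)[C@@H](CO[Si](C(C)C)(C(C)C)C(C)C)[C@@H]1CC(=O)OCCc1ccc(OCc2ccccc2)c(OCc2ccccc2)c1 | intermediate
20 | methyl (2S,3R,4S)-4-{2-[2-(3,4-bis(benzyloxy)phenyl)ethoxy]-2-oxoethyl}-3-(hydroxymethyl)-2-methyl-3,4-dihydro-2H-pyran-5-carboxylate | COC(=O)C1=CO[C@@H](C)[C@@H](CO)[C@@H]1CC(=O)OCCc1ccc(OCc2ccccc2)c(OCc2ccccc2)c1 | intermediate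
21 | methyl (2S,3S,4S)-4-{2-[2-(3,4-bis(benzyloxy)phenyl)ethoxy]-2-oxoethyl}-3-formyl-2-methyl-3,4-dihydro-2H-pyran-5-carboxylate | COC(=O)C1=CO[C@@H](C)[C@@H](C=O)[C@@H]1CC(=O)OCCc1ccc(OCc2ccccc2)c(OCc2ccccc2)c1 | intermediate
22 | methyl (2S,3S,4S)-4-{2-[2-(3,4-dihydroxyphenyl)ethoxy]-2-oxoethyl}-3-formyl-2-methyl-3,4-dihydro-2H-pyran-5-carboxylate | COC(=O)C1=CO[C@@H](C)[C@@H](C=O)[C@@H]1CC(=O)OCCc1ccc(O)c(O)c1 | target

**Step count**
Total: 14 steps. Longest linear sequence: 11 steps (steps 1–6 and 10–14, from methyl acetoacetate); the malonate branch (steps 7–9) joins at step 10.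

**Steps most likely to fail**

Step 4. The ester on the central diene carbon lowers the nucleophilicity of the diene, so cycloaddition may be slower than hydrolysis of the diene or deactivation of the catalyst, and face and endo discrimination with the small acetaldehyde may be incomplete. The fallback is an auxiliary-controlled aldol route that sets out from acetaldehyde 7 and comes back at pyranone 9.
- Methyl 3-hydroxypropanoate is silylated (TIPSCl, imidazole) to methyl 3-(triisopropylsilyloxy)propanoate F1 and saponified (LiOH) to 3-(triisopropylsilyloxy)propanoic acid F2.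
- F2 is coupled through its pivaloyl mixed anhydride with lithiated (R)-4-benzyloxazolidin-2-one to (R)-4-benzyl-3-[3-(triisopropylsilyloxy)propanoyl]oxazolidin-2-one F3.
- The (Z)-boron enolate of F3 (Bu2BOTf, iPr2NEt, CH2Cl2, −78 °C) adds to 7 in an Evans syn aldol reaction to give (R)-4-benzyl-3-{(2R,3S)-3-hydroxy-2-[(triisopropylsilyloxy)methyl]butanoyl}oxazolidin-2-one F4.
- Transamidation (AlMe3, MeONHMe·HCl) gives (2R,3S)-3-hydroxy-N-methoxy-N-methyl-2-[(triisopropylsilyloxy)methyl]butanamide F5, and excess lithium enolate of methyl acetate (LiN(iPr)2, MeOAc, THF, −78 °C) converts it into methyl (4R,5S)-5-hydroxy-3-oxo-4-[(triisopropylsilyloxy)methyl]hexanoate F6.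
- Condensation of F6 with N,N-dimethylformamide dimethyl acetal and brief acid treatment closes the ring by oxa-Michael addition–elimination to 9.

Step 10. Retro-Michael loss of the stabilised malonate may outrun expulsion of methoxide, so that the acetal is recovered, and approach syn to the C3 arm would erode the 3,4-trans relation. The fallback is a cuprate route that sets out from acetal 11 and comes back at ester 19.
- Vinylmagnesium bromide with CuBr·SMe2 and Me3SiCl (THF, −78 °C) delivers a vinyl group to C4 anti to the C3 substituent, and the resulting enolate or ketene acetal loses methoxide on mildly acidic work-up to give methyl (2S,3R,4S)-2-methyl-3-[(triisopropylsilyloxy)methyl]-4-vinyl-3,4-dihydro-2H-pyran-5-carboxylate F7.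
- Hydroboration of the terminal alkene (9-BBN; NaBO3) gives methyl (2S,3R,4S)-4-(2-hydroxyethyl)-2-methyl-3-[(triisopropylsilyloxy)methyl]-3,4-dihydro-2H-pyran-5-carboxylate F8.
- Oxidation (TEMPO, PhI(OAc)2, MeCN–H2O) gives 2-{(2S,3R,4S)-5-(methoxycarbonyl)-2-methyl-3-[(triisopropylsilyloxy)methyl]-3,4-dihydro-2H-pyran-4-yl}acetic acid F9, which is esterified with alcohol 13 (EDC·HCl, DMAP) to 19.

Step 5. Conjugate delivery of hydride to the doubly activated C6 may compete with carbonyl reduction. The fallback masks C6 first; it sets out from pyranone 9 and comes back at acetal 11, bypassing step 6.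
- NaOMe in MeOH adds methoxide to C6 to give, as its enolate, methyl (2S,3R)-6-methoxy-2-methyl-4-oxo-3-[(triisopropylsilyloxy)methyl]tetrahydro-2H-pyran-5-carboxylate F10.
- After neutralisation with AcOH, NaBH4 reduces the ketone to methyl (2S,3S)-4-hydroxy-6-methoxy-2-methyl-3-[(triisopropylsilyloxy)methyl]tetrahydro-2H-pyran-5-carboxylate F11.
- Mesylation (MsCl, Et3N) gives methyl (2S,3R)-6-methoxy-2-methyl-4-(methylsulfonyloxy)-3-[(triisopropylsilyloxy)methyl]tetrahydro-2H-pyran-5-carboxylate F12, and E1cB elimination with DBU gives the C4=C5 enoate acetal 11.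

Further compounds
F1 | step 4 | methyl 3-(triisopropylsilyloxy)propanoate | COC(=O)CCO[Si](C(C)C)(C(C)C)C(C)C
F2 | step 4 | 3-(triisopropylsilyloxy)propanoic acid | OC(=O)CCO[Si](C(C)C)(C(C)C)C(C)C
F3 | step 4 | (R)-4-benzyl-3-[3-(triisopropylsilyloxy)propanoyl]oxazolidin-2-one | O=C(CCO[Si](C(C)C)(C(C)C)C(C)C)N1[C@H](Cc2ccccc2)COC1=O
F4 | step 4 | (R)-4-benzyl-3-{(2R,3S)-3-hydroxy-2-[(triisopropylsilyloxy)methyl]butanoyl}oxazolidin-2-one | C[C@H](O)[C@@H](CO[Si](C(C)C)(C(C)C)C(C)C)C(=O)N1[C@H](Cc2ccccc2)COC1=O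
F5 | step 4 | (2R,3S)-3-hydroxy-N-methoxy-N-methyl-2-[(triisopropylsilyloxy)methyl]butanamide | C[C@H](O)[C@@H](CO[Si](C(C)C)(C(C)C)C(C)C)C(=O)N(C)OC
F6 | step 4 | methyl (4R,5S)-5-hydroxy-3-oxo-4-[(triisopropylsilyloxy)methyl]hexanoate | C[C@H](O)[C@@H](CO[Si](C(C)C)(C(C)C)C(C)C)C(=O)CC(=O)OC
F7 | step 10 | methyl (2S,3R,4S)-2-methyl-3-[(triisopropylsilyloxy)methyl]-4-vinyl-3,4-dihydro-2H-pyran-5-carboxylate | COC(=O)C1=CO[C@@H](C)[C@@H](CO[Si](C(C)C)(C(C)C)C(C)C)[C@@H]1C=C
F8 | step 10 | methyl (2S,3R,4S)-4-(2-hydroxyethyl)-2-methyl-3-[(triisopropylsilyloxy)methyl]-3,4-dihydro-2H-pyran-5-carboxylate | COC(=O)C1=CO[C@@H](C)[C@@H](CO[Si](C(C)C)(C(C)C)C(C)C)[C@@H]1CCO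
F9 | step 10 | 2-{(2S,3R,4S)-5-(methoxycarbonyl)-2-methyl-3-[(triisopropylsilyloxy)methyl]-3,4-dihydro-2H-pyran-4-yl}acetic acid | COC(=O)C1=CO[C@@H](C)[C@@H](CO[Si](C(C)C)(C(C)C)C(C)C)[C@@H]1CC(=O)O
F10 | step 5 | methyl (2S,3R)-6-methoxy-2-methyl-4-oxo-3-[(triisopropylsilyloxy)methyl]tetrahydro-2H-pyran-5-carboxylate | COC(=O)C1C(=O)[C@H](CO[Si](C(C)C)(C(C)C)C(C)C)[C@H](C)OC1OC
F11 | step 5 | methyl (2S,3S)-4-hydroxy-6-methoxy-2-methyl-3-[(triisopropylsilyloxy)methyl]tetrahydro-2H-pyran-5-carboxylate | COC(=O)C1C(O)[C@H](CO[Si](C(C)C)(C(C)C)C(C)C)[C@H](C)OC1OC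
F12 | step 5 | methyl (2S,3R)-6-methoxy-2-methyl-4-(methylsulfonyloxy)-3-[(triisopropylsilyloxy)methyl]tetrahydro-2H-pyran-5-carboxylate | COC(=O)C1C(OS(C)(=O)=O)[C@H](CO[Si](C(C)C)(C(C)C)C(C)C)[C@H](C)OC1OC
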